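The data were computed for an exercise; the scatter is artificial.

At early times in the theta run you see Q rise first and G follow it, so this is a chain, and you want G in a flask at twice the concentration, with the same equivalents.

| setting | theta | flask |
|---|---|---|
| J | 0.40 M | 0.80 M |
| E | 2 equiv | 2.00 equiv |
| X | 0.50 equiv | 0.500 equiv |
| remark | run made earlier |  |
| time |  | 50 min |

theta run (percent of the J charged)

| time / min | G / % | Q / % |
|---|---|---|
| 3.00 | 0.9 | 8.1 |
| 10.0 | 3.8 | 12.0 |
| 20.0 | 5.6 | 10.0 |
| 25.0 | 7.6 | 9.9 |
| 40.0 | 8.4 | 7.8 |
| 50.0 | 9.9 | 7.1 |

(each reading ± 0.5 percentage points)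

- what was read earlier has a scatter of 0.5 percentage points, one standard deviation
- no earlier run changes the charge of E; that part of a forecast is a guess
- no earlier run changes the charge of X; that part of a forecast is a guess

- equivalents of E to J, everything else as given, that leave most G at 50 min
- the amount of G then, in percent of the J charged
- the amount of G with the amounts as given

Suppose every step is a meeting of two molecules. Then scaling all concentrations up and the time down by one factor leaves each percentage unchanged, and the clock is the exposure (a reduced time for second-order steps). The last theta reading stands at 20.0 M·min of exposure, charged [J] times time, and the flask reaches 40.0 M·min of exposure, twice as much.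

So you must extrapolate. Between 25.0 min and 50.0 min the theta readings show G gaining 2.3 percentage points and Q shrinking by a factor 0.717, and the flask needs two more such spans. Let that gain continue unchanged and G reaches 14.5%, a loose ceiling. Shrink each span's gain by that factor of Q, and my ceiling tightens to 12.7%. For a floor, let G stop gaining and sink with Q: 5.09%. I commit to the middle, 8.91%. No earlier run varied E, so I give no optimum.

The forecast puts G at 11.5%, above my middle but inside my bracket, and guesses 44% at 10 equiv of E, since “more E only pushes G higher”.

The flask gives G 8.38%, inside the bracket at an exposure of 40.0 M·min, and its best over E is 9.26% at 2.97 equiv.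

    J + E ⇌ X + Q (K = 1.00, k = 0.0530 M⁻¹ min⁻¹)
    Q + E ⇌ X + G (K = 3.20, k = 0.0550 M⁻¹ min⁻¹)
    G + E ⇌ X + D (K = 0.130, k = 0.00330 M⁻¹ min⁻¹)
    Q + E → L (k = 0.230 M⁻¹ min⁻¹)

The equations above are meetings of two molecules, as the exposure assumes. Now take the neighbouring flask with 0.20 M of J, read at 50 min. Its exposure is 10.0 M·min, which equals the theta run's at 25.0 min, so you read off G 7.6% and Q 9.9%. That neighbouring flask holds G 7.26% and Q 9.39%, differences of 0.34 points and 0.51 points against a scatter of 0.5 points.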